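The route rests on cutting the bond between the ipso carbon of the 3,4-dimethoxyphenyl ring (ring A) and the benzylic carbinol carbon C7. The aldehyde partner is hidden as a 2-hydroxy-2,3-dihydro-1,4-benzodioxine (lactol), in which C7 is tied to the phenolic oxygen of ring B that lies ortho to the C8–O aryl ether. 3,4-Dimethoxyphenylmagnesium bromide opens this temporary ring. The liberated magnesium phenoxide, the ether oxygen and the aldehyde oxygen form a rigid chelate, so one operation should make the aryl–C7 bond, set C7 threo to C8 and unveil the free phenol. C8 comes from D-glycerate by Mitsunobu inversion. The 3-hydroxypropanoyl chain travels as a silyl-protected arylalkyne.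

Key step: step 7

Remark: ring A is the 3,4-dimethoxyphenyl ring and ring B the trioxygenated, acyl-bearing ring; C7, C8 and C9 are the benzylic carbinol carbon, the aryloxy-bearing carbon and the CH2OH carbon. Compounds 1, 2, 4 and 11 (11 as a 0.5 M solution in THF) are assumed to be catalogue chemicals.

Step 1
Reactants: 1 5-bromo-2-hydroxy-3-methoxybenzaldehyde; 2 tert-butyldimethyl(prop-2-yn-1-yloxy)silane
Product: 3 5-{3-[(tert-butyldimethylsilyl)oxy]prop-1-yn-1-yl}-2-hydroxy-3-methoxybenzaldehyde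
Conditions: PdCl2(PPh3)2 (3 mol %), CuI (5 mol %), Et3N, DMF, 60 °C
Reagents that add atoms: none
Why: Sonogashira coupling at the aryl bromide para to the phenol should tolerate the aldehyde and the hydrogen-bonded phenol, and installs the alkyne that masks the 3-hydroxypropanoyl chain against the later hydride and Grignard steps.

Step 2
Reactants: 4 methyl (4R)-2,2-dimethyl-1,3-dioxolane-4-carboxylate
Product: 5 methyl (2R)-2,3-dihydroxypropanoate
Conditions: Dowex 50WX8 (H+), MeOH, rt
Reagents that add atoms: none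
Why: Acid-catalysed transacetalisation in methanol should release the diol without touching the stereocentre, and ester exchange with the solvent is degenerate.

Step 3
Reactants: 5 methyl (2R)-2,3-dihydroxypropanoate
Product: 6 methyl (2R)-3-[(tert-butyldiphenylsilyl)oxy]-2-hydroxypropanoate
Conditions: TBDPSCl, imidazole, CH2Cl2, 0 °C
Reagents that add atoms: tert-butyl(chloro)diphenylsilane (TBDPSCl), CC(C)(C)[Si](Cl)(c1ccccc1)c1ccccc1
Why: Selective silylation of the primary hydroxyl is expected because the secondary hydroxyl is hindered and deactivated by the ester; the bulky, poorly coordinating TBDPS ether is chosen so that O9 does not compete as a chelating site in step 7.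

Step 4
Reactants: 3 5-{3-[(tert-butyldimethylsilyl)oxy]prop-1-yn-1-yl}-2-hydroxy-3-methoxybenzaldehyde; 6 methyl (2R)-3-[(tert-butyldiphenylsilyl)oxy]-2-hydroxypropanoate
Product: 7 methyl (2S)-2-[4-{3-[(tert-butyldimethylsilyl)oxy]prop-1-yn-1-yl}-2-formyl-6-methoxyphenoxy]-3-[(tert-butyldiphenylsilyl)oxy]propanoate
Conditions: PPh3, DIAD, THF, 0 °C → rt
Reagents that add atoms: none
Why: Mitsunobu etherification of the acidic salicylaldehyde-type phenol with the α-hydroxy ester should proceed by SN2 inversion, converting the (R)-carbinol into the (S)-aryloxy centre that becomes C8; the only free phenol of 3 fixes which ring-B oxygen carries C8.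

Step 5
Reactants: 7 methyl (2S)-2-[4-{3-[(tert-butyldimethylsilyl)oxy]prop-1-yn-1-yl}-2-formyl-6-methoxyphenoxy]-3-[(tert-butyldiphenylsilyl)oxy]propanoate
Product: 9 methyl (2S)-2-[4-{3-[(tert-butyldimethylsilyl)oxy]prop-1-yn-1-yl}-2-hydroxy-6-methoxyphenoxy]-3-[(tert-butyldiphenylsilyl)oxy]propanoate, via aryl formate 8 (not isolated)
Conditions: mCPBA, CH2Cl2, 0 °C → rt; then Et3N (cat.), MeOH, 0 °C
Reagents that add atoms: 3-chloroperoxybenzoic acid (mCPBA), O=C(OO)c1cccc(Cl)c1
Why: Baeyer–Villiger (Dakin-type) oxidation with migration of the ortho-alkoxy-activated aryl group should give the formate, whose mild methanolysis places the phenolic OH ortho to the C8–O ether; the alkyne reacts far more slowly with peracid, and any material that lactonises gives the same lactol in step 6.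

Step 6
Reactants: 9 methyl (2S)-2-[4-{3-[(tert-butyldimethylsilyl)oxy]prop-1-yn-1-yl}-2-hydroxy-6-methoxyphenoxy]-3-[(tert-butyldiphenylsilyl)oxy]propanoate
Product: 10 (3S)-7-{3-[(tert-butyldimethylsilyl)oxy]prop-1-yn-1-yl}-3-{[(tert-butyldiphenylsilyl)oxy]methyl}-5-methoxy-2,3-dihydro-1,4-benzodioxin-2-ol (both C2 anomers)
Conditions: DIBAL-H (2.3 equiv), CH2Cl2, −78 °C; then MeOH, aq. Rochelle salt
Reagents that add atoms: none
Why: DIBAL-H partial reduction of the α-alkoxy ester through a chelated tetrahedral aluminate should stop at the aldehyde level, which the neighbouring phenol captures as the six-membered lactol; the C8 centre is not touched and the anomeric mixture is used as such.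

Step 7
Reactants: 10 (3S)-7-{3-[(tert-butyldimethylsilyl)oxy]prop-1-yn-1-yl}-3-{[(tert-butyldiphenylsilyl)oxy]methyl}-5-methoxy-2,3-dihydro-1,4-benzodioxin-2-ol; 11 (3,4-dimethoxyphenyl)magnesium bromide
Product: 13 (1S,2S)-2-[4-{3-[(tert-butyldimethylsilyl)oxy]prop-1-yn-1-yl}-2-hydroxy-6-methoxyphenoxy]-3-[(tert-butyldiphenylsilyl)oxy]-1-(3,4-dimethoxyphenyl)propan-1-ol, via ring-opened aldehyde bromomagnesium phenoxide 12 (not isolated)
Conditions: 11 (3.2 equiv, 0.5 M in THF), CH2Cl2, −78 → 0 °C; then pH 7 buffer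
Reagents that add atoms: none
Why: The first equivalent of 11 deprotonates the lactol, the magnesium lactolate opens to aldehyde 12 with its bromomagnesium phenoxide held next to the C8 ether oxygen, and a further equivalent of 11 adds its aryl carbon to the aldehyde carbon. The closest known reaction types are the ring-opening Grignard addition to lactols and the Cram-chelate addition to α-alkoxy aldehydes. No ring is closed; the temporary 1,4-dioxane ring is opened and both lactol anomers converge on the same aldehyde. The new C7 centre is controlled by the existing (S)-C8 centre: magnesium bound to the phenoxide oxygen, the ether oxygen and the carbonyl oxygen locks the O=C7–C8–O unit syn-periplanar, and the aryl group attacks the face anti to the CH2OTBDPS group (the face of C8–H), which corresponds to the 7S,8S (threo) arrangement. The step needs chelate control over Felkin–Anh or β-chelate pathways and addition over enolisation; the covalently anchored magnesium phenoxide, the bulky non-coordinating TBDPS ether on O9, CH2Cl2 as main solvent and low temperature are relied on for this.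

Step 8
Reactants: 13 (1S,2S)-2-[4-{3-[(tert-butyldimethylsilyl)oxy]prop-1-yn-1-yl}-2-hydroxy-6-methoxyphenoxy]-3-[(tert-butyldiphenylsilyl)oxy]-1-(3,4-dimethoxyphenyl)propan-1-ol
Product: 14 3-[(tert-butyldimethylsilyl)oxy]-1-[4-{[(1S,2S)-3-[(tert-butyldiphenylsilyl)oxy]-1-(3,4-dimethoxyphenyl)-1-hydroxypropan-2-yl]oxy}-3-hydroxy-5-methoxyphenyl]propan-1-one
Conditions: (IPr)AuNTf2 (3 mol %), 1,4-dioxane/H2O (4:1), 50 °C
Reagents that add atoms: water, O
Why: Gold(I)-catalysed alkyne hydration should deliver water to the alkyne carbon attached to ring B, which is aryl-stabilised and remote from the inductively withdrawing CH2OSi group, giving the aryl ketone without touching either stereocentre.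

Step 9
Reactants: 14 3-[(tert-butyldimethylsilyl)oxy]-1-[4-{[(1S,2S)-3-[(tert-butyldiphenylsilyl)oxy]-1-(3,4-dimethoxyphenyl)-1-hydroxypropan-2-yl]oxy}-3-hydroxy-5-methoxyphenyl]propan-1-one
Product: 15 1-[4-{[(1S,2S)-1-(3,4-dimethoxyphenyl)-1,3-dihydroxypropan-2-yl]oxy}-3-hydroxy-5-methoxyphenyl]-3-hydroxypropan-1-one
Conditions: TBAF, AcOH (1:1), THF, rt
Reagents that add atoms: none
Why: Fluoride-mediated cleavage of both silyl ethers, buffered with acetic acid, should free the two primary alcohols without β-elimination or retro-aldol cleavage of the β-hydroxy ketone and without ionising the benzylic alcohol.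

Compound list
1 | 5-bromo-2-hydroxy-3-methoxybenzaldehyde | COc1cc(Br)cc(C=O)c1O | starting material
2 | tert-butyldimethyl(prop-2-yn-1-yloxy)silane | C#CCO[Si](C)(C)C(C)(C)C | starting material
3 | 5-{3-[(tert-butyldimethylsilyl)oxy]prop-1-yn-1-yl}-2-hydroxy-3-methoxybenzaldehyde | COc1cc(C#CCO[Si](C)(C)C(C)(C)C)cc(C=O)c1O | intermediate
4 | methyl (4R)-2,2-dimethyl-1,3-dioxolane-4-carboxylate | COC(=O)[C@H]1COC(C)(C)O1 | starting material
5 | methyl (2R)-2,3-dihydroxypropanoate | COC(=O)[C@H](O)CO | intermediate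
6 | methyl (2R)-3-[(tert-butyldiphenylsilyl)oxy]-2-hydroxypropanoate | COC(=O)[C@H](O)CO[Si](c1ccccc1)(c1ccccc1)C(C)(C)C | intermediate
7 | methyl (2S)-2-[4-{3-[(tert-butyldimethylsilyl)oxy]prop-1-yn-1-yl}-2-formyl-6-methoxyphenoxy]-3-[(tert-butyldiphenylsilyl)oxy]propanoate | COC(=O)[C@@H](Oc1c(C=O)cc(C#CCO[Si](C)(C)C(C)(C)C)cc1OC)CO[Si](c1ccccc1)(c1ccccc1)C(C)(C)C | intermediate
8 | methyl (2S)-2-[4-{3-[(tert-butyldimethylsilyl)oxy]prop-1-yn-1-yl}-2-(formyloxy)-6-methoxyphenoxy]-3-[(tert-butyldiphenylsilyl)oxy]propanoate (aryl formate) | COC(=O)[C@@H](Oc1c(OC=O)cc(C#CCO[Si](C)(C)C(C)(C)C)cc1OC)CO[Si](c1ccccc1)(c1ccccc1)C(C)(C)C | intermediate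
9 | methyl (2S)-2-[4-{3-[(tert-butyldimethylsilyl)oxy]prop-1-yn-1-yl}-2-hydroxy-6-methoxyphenoxy]-3-[(tert-butyldiphenylsilyl)oxy]propanoate | COC(=O)[C@@H](Oc1c(O)cc(C#CCO[Si](C)(C)C(C)(C)C)cc1OC)CO[Si](c1ccccc1)(c1ccccc1)C(C)(C)C | intermediate
10 | (3S)-7-{3-[(tert-butyldimethylsilyl)oxy]prop-1-yn-1-yl}-3-{[(tert-butyldiphenylsilyl)oxy]methyl}-5-methoxy-2,3-dihydro-1,4-benzodioxin-2-ol (both C2 anomers) | OC1Oc2cc(C#CCO[Si](C)(C)C(C)(C)C)cc(OC)c2O[C@H]1CO[Si](c1ccccc1)(c1ccccc1)C(C)(C)C | intermediate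
11 | (3,4-dimethoxyphenyl)magnesium bromide | COc1ccc([Mg]Br)cc1OC | starting material
12 | bromomagnesium 5-{3-[(tert-butyldimethylsilyl)oxy]prop-1-yn-1-yl}-2-{[(2S)-1-[(tert-butyldiphenylsilyl)oxy]-3-oxopropan-2-yl]oxy}-3-methoxyphenolate (ring-opened aldehyde) | Br[Mg]Oc1cc(C#CCO[Si](C)(C)C(C)(C)C)cc(OC)c1O[C@H](C=O)CO[Si](c1ccccc1)(c1ccccc1)C(C)(C)C | intermediate
13 | (1S,2S)-2-[4-{3-[(tert-butyldimethylsilyl)oxy]prop-1-yn-1-yl}-2-hydroxy-6-methoxyphenoxy]-3-[(tert-butyldiphenylsilyl)oxy]-1-(3,4-dimethoxyphenyl)propan-1-ol | COc1ccc([C@H](O)[C@H](CO[Si](c2ccccc2)(c2ccccc2)C(C)(C)C)Oc2c(O)cc(C#CCO[Si](C)(C)C(C)(C)C)cc2OC)cc1OC | intermediate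
14 | 3-[(tert-butyldimethylsilyl)oxy]-1-[4-{[(1S,2S)-3-[(tert-butyldiphenylsilyl)oxy]-1-(3,4-dimethoxyphenyl)-1-hydroxypropan-2-yl]oxy}-3-hydroxy-5-methoxyphenyl]propan-1-one | COc1ccc([C@H](O)[C@H](CO[Si](c2ccccc2)(c2ccccc2)C(C)(C)C)Oc2c(O)cc(C(=O)CCO[Si](C)(C)C(C)(C)C)cc2OC)cc1OC | intermediate
15 | 1-[4-{[(1S,2S)-1-(3,4-dimethoxyphenyl)-1,3-dihydroxypropan-2-yl]oxy}-3-hydroxy-5-methoxyphenyl]-3-hydroxypropan-1-one | COc1ccc([C@H](O)[C@H](CO)Oc2c(O)cc(C(=O)CCO)cc2OC)cc1OC | target

Total step count: 9. Longest linear sequence: 8 steps (4 → 5 → 6 → 7 → 9 → 10 → 13 → 14 → 15).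

Steps most likely to fail

1. Step 7. The facial selectivity may erode if an open Felkin–Anh transition state competes with the chelate, and C8 may epimerise or O9 may be eliminated if the Grignard reagent enolises the aldehyde. Fallback, setting out from 9: the ester is converted with MeNH(OMe)·HCl and iPrMgCl (THF, −20 °C) into (2S)-2-[4-{3-[(tert-butyldimethylsilyl)oxy]prop-1-yn-1-yl}-2-hydroxy-6-methoxyphenoxy]-3-[(tert-butyldiphenylsilyl)oxy]-N-methoxy-N-methylpropanamide F1. Addition of 11 (THF, −40 → 0 °C) to this Weinreb amide should give the aryl ketone (2S)-2-[4-{3-[(tert-butyldimethylsilyl)oxy]prop-1-yn-1-yl}-2-hydroxy-6-methoxyphenoxy]-3-[(tert-butyldiphenylsilyl)oxy]-1-(3,4-dimethoxyphenyl)propan-1-one F2. Its C7 carbonyl is then reduced under catalyst control by Noyori–Ikariya transfer hydrogenation (RuCl[(R,R)-TsDPEN](p-cymene), HCO2H/Et3N). With the aryl group in its usual position this should give the 7S carbinol, and because the C8–H of the ketone is labile the reduction can run as a dynamic kinetic resolution. The fallback rejoins the route at 13.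

2. Step 8. The cationic gold medium may ionise the electron-rich benzylic C7–OH (epimerisation, or closure onto the ring-B phenol), or water may add with imperfect regiocontrol. Fallback, setting out from 13: global desilylation (TBAF, AcOH, THF) gives (1S,2S)-1-(3,4-dimethoxyphenyl)-2-[2-hydroxy-4-(3-hydroxyprop-1-yn-1-yl)-6-methoxyphenoxy]propane-1,3-diol F3. Hydroxyl-directed ruthenium-catalysed trans-hydrosilylation ([Cp*Ru(MeCN)3]PF6, BnMe2SiH, acetone, 0 °C → rt) should place silicon on the alkyne carbon attached to ring B, giving (1S,2S)-2-[4-{(1Z)-1-[benzyl(dimethyl)silyl]-3-hydroxyprop-1-en-1-yl}-2-hydroxy-6-methoxyphenoxy]-1-(3,4-dimethoxyphenyl)propane-1,3-diol F4. Tamao–Fleming oxidation (TBAF, THF; then H2O2, KHCO3, MeOH) converts the vinylsilane into the β-hydroxy ketone under non-acidic conditions. The fallback rejoins the route at 15.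

3. Step 4. Oxyphosphonium displacement by the doubly ortho-substituted, hydrogen-bonded phenol may be slow, allowing elimination or partial loss of configuration at the glycerate carbon. Fallback, setting out from 6: the alcohol is converted (Tf2O, 2,6-lutidine, CH2Cl2, −78 °C) into methyl (2R)-3-[(tert-butyldiphenylsilyl)oxy]-2-{[(trifluoromethyl)sulfonyl]oxy}propanoate F5. This triflate is displaced by the phenoxide of 3 (K2CO3, MeCN, −20 → 0 °C) in a direct SN2 reaction with inversion. The fallback rejoins the route at 7.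

Further compounds
F1 | step 7 | (2S)-2-[4-{3-[(tert-butyldimethylsilyl)oxy]prop-1-yn-1-yl}-2-hydroxy-6-methoxyphenoxy]-3-[(tert-butyldiphenylsilyl)oxy]-N-methoxy-N-methylpropanamide | CON(C)C(=O)[C@@H](Oc1c(O)cc(C#CCO[Si](C)(C)C(C)(C)C)cc1OC)CO[Si](c1ccccc1)(c1ccccc1)C(C)(C)C
F2 | step 7 | (2S)-2-[4-{3-[(tert-butyldimethylsilyl)oxy]prop-1-yn-1-yl}-2-hydroxy-6-methoxyphenoxy]-3-[(tert-butyldiphenylsilyl)oxy]-1-(3,4-dimethoxyphenyl)propan-1-one | COc1ccc(C(=O)[C@H](CO[Si](c2ccccc2)(c2ccccc2)C(C)(C)C)Oc2c(O)cc(C#CCO[Si](C)(C)C(C)(C)C)cc2OC)cc1OC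
F3 | step 8 | (1S,2S)-1-(3,4-dimethoxyphenyl)-2-[2-hydroxy-4-(3-hydroxyprop-1-yn-1-yl)-6-methoxyphenoxy]propane-1,3-diol | COc1ccc([C@H](O)[C@H](CO)Oc2c(O)cc(C#CCO)cc2OC)cc1OC
F4 | step 8 | (1S,2S)-2-[4-{(1Z)-1-[benzyl(dimethyl)silyl]-3-hydroxyprop-1-en-1-yl}-2-hydroxy-6-methoxyphenoxy]-1-(3,4-dimethoxyphenyl)propane-1,3-diol | COc1ccc([C@H](O)[C@H](CO)Oc2c(O)cc(/C(=C/CO)[Si](C)(C)Cc3ccccc3)cc2OC)cc1OC
F5 | step 4 | methyl (2R)-3-[(tert-butyldiphenylsilyl)oxy]-2-{[(trifluoromethyl)sulfonyl]oxy}propanoate | COC(=O)[C@H](OS(=O)(=O)C(F)(F)F)CO[Si](c1ccccc1)(c1ccccc1)C(C)(C)C
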